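Remark on the chemistry: all chiral intermediates are racemic, and the descriptors in the SMILES show only the relative (cis) configuration at C2 and C4. Both centres are erased before the target is reached. The C4 hydroxyl is carried as a triisopropylsilyl ether, because that group has no Si–CH3 bonds that a strong base could attack in step 5.

## Analysis of the target

Sideritiflavone (18) is a flavone: a γ-pyrone (ring C) fused to a benzene ring (ring A), with a catechol (ring B) on C2. It has no stereocentre, so any sp3 centre used on the way has to disappear again. Ring A is fully substituted: C5 carries a free hydroxyl hydrogen-bonded to the C4 carbonyl, C6, C7 and C8 carry methoxyls, and C4a and C8a are the fusion atoms. The sensitive parts are the catechol (oxidised to an o-quinone by many reagents), the electron-rich ring A (its C5–OH/C8–OMe pair is a hydroquinone monoether open to oxidative demethylation) and the pyrone, which hot alkoxide opens. The difficulty is not the skeleton but placing four adjacent oxygens on ring A with exactly one of them unmethylated. The strategy rests on the fact that C5–OH is para to C8–OMe with C6 and C7 between them. A 2,3,4-trimethoxy-4-alkenylcyclobutenone delivers exactly this pattern when it opens to a dienylketene and closes onto the alkene. The ketene carbon becomes C5, and the C4a=C8a bond is supplied as the double bond of a cyclic enol ether that already is ring C.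

## Retrosynthetic reasoning

18 to 17. The two C–O bonds of an isopropylidene ketal on the catechol are the last to be cleaved. The catechol is the most oxidation-prone part of 18, so it stays masked through every oxidative step. The ketal has no acidic C–H, which matters for the organolithium step.

17 to 14. Ring C is taken back in oxidation level: the C2=C3 bond of 17 comes from flavanone 16 by dehydrogenation, the C4 carbonyl of 16 from the benzylic alcohol of diol 15, and 15 from silyl ether 14. This gains a ring C in which C4 is sp3, so that before ring A exists the C4a=C8a bond can be an isolated enol-ether double bond. The stereocentres this introduces at C2 and C4 are both removed on the way forward.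

14 to 11 (key disconnection). The C4a–C5 bond of ring A is cut. Tautomerising phenol 14 to dienone 13 and opening the six-membered ring gives dienylketene 12, which is the ring-opened form of cyclobutenone 11. The cut is made here because it turns a hexasubstituted benzene into a four-membered ring that already carries all four oxygens in the right order and the right state of alkylation. The forward reaction has to open the cyclobutenone with the pyranyl group turned toward the ketene and close the ketene carbon onto the enol-ether β-carbon.

11 to 7 and 8. The bond between the carbinol carbon (later C8) and the enol-ether carbon (later C8a) is cut, together with the O–CH3 bond on the carbinol oxygen. This leads to dimethyl squarate 8 and vinyllithium 9, the latter formed from enol ether 7 by removal of the vinylic proton next to the ring oxygen. Because 8 is symmetric, addition to either carbonyl gives the same alkoxide 10. The carbinol oxygen must be methylated before the ring expansion so that C8–OMe and C5–OH come out differentiated. Lithiation, addition and methylation are run in one flask, so neither the carbanion nor the acid-labile carbinol is isolated.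

7 to 5. The silyl ether comes from allylic alcohol 6, and 6 from 1,2-reduction of dihydropyranone 5. The C4 oxygen is kept because it becomes the flavone carbonyl.

5 to 2 and 3. The O1–C6 and C2–C3 bonds of the pyranone are cut in a hetero-Diels–Alder sense. This gives aldehyde 2, which brings ring B and C2, and Danishefsky's diene 3, which brings C3 to C6 and the C4 oxygen.

2 to 1. Aldehyde 2 is the isopropylidene ketal of 3,4-dihydroxybenzaldehyde 1.

## Alternatives that were turned down

Alternative 1: The C6–O and C8–O bonds of the two flanking methoxyls are cut. The flavone A1, which is the diphenylmethylene ketal of the target, would arise from the 6,8-dibromide A2 by a double displacement of bromide by NaOMe mediated by CuBr (monovalent copper). A2 would come from luteolin A3 by ketalisation, 7-O-methylation and bromination.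
- For: the whole carbon skeleton is bought, ring A brominates reliably at its only two free positions, and the route is about five steps. On step economy it is clearly stronger than the chosen route.
- Against: each C–Br site is flanked by two ortho substituents, and the displacement needs hot, strongly basic methoxide on the finished flavone. Under these conditions the pyrone can be opened and the C5 phenoxide deactivates the ring. Reductive loss of one bromine would give mono-methoxy flavones that differ from A1 by a single OMe and are hard to separate.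
- Comparison: the chosen strategy is longer, but every ring-A oxygen is placed by construction from 8, and no harsh step is run on the complete flavone.

Alternative 2: Ring C is cut at C8a–O1, C4a–C4 and O1–C2. Fluoride would release a symmetric tetramethoxy aryne from silyl triflate A5. The carboxylate of arylpropiolic acid A6 adds to it, the aryl anion takes over the acyl group, and the resulting phenoxide closes onto the ynone to give flavone A4.
- For: it is convergent, the aryne is symmetric so there is no regiochemical question, and three bonds of ring C form in one flask. It is as strong as the chosen strategy on regiocontrol and probably shorter in its longest linear sequence.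
- Against: the hard part, a benzene with four adjacent oxygens, is only moved into A5, which needs several steps from a pentaoxygenated arene. The electron-rich, doubly ortho-substituted aryne may stop at simple O-arylation, and five-membered (aurone) closure competes with the six-membered one. A4 carries C5 as a methyl ether, so a selective peri demethylation and a debenzylation must follow.
- Comparison: the chosen strategy takes the four oxygens from a commodity four-carbon block and delivers the free C5 hydroxyl directly.

Alternative 3: Ring B is cut at C1'–C2' and C5'–C6'. A thermal [4+2] cycloaddition of ethynylchromone A8 with diene A9 would give cyclohexadiene A7, which would then be oxidised to the arene and desilylated.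
- For: the catechol appears late without ketal or benzyl protection, and only two hydrogens have to be removed to aromatise.
- Against: for this target ring B is the easy ring, available as 1. A8 already contains the complete 5-hydroxy-6,7,8-trimethoxychromone, so the real problem must be solved beforehand by another route and an alkyne must then be attached. The chromone C2=C3 bond is a second dienophile. The bis-silyl enediol in A7 is prone to hydrolysis to a diketone and to over-oxidation to an o-quinone.
- Comparison: it is weaker than the chosen strategy on every count except protecting-group economy for ring B. The chosen route spends its key step on ring A, where the difficulty lies.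

Key step: step 6

## Route

Step 1
Reactants: 1 3,4-dihydroxybenzaldehyde
Product: 2 2,2-dimethyl-1,3-benzodioxole-5-carbaldehyde
Conditions: 2,2-dimethoxypropane, TsOH·H2O (cat.), toluene, reflux, MeOH removed over 4 Å MS (Soxhlet); aq NaHCO3
Reagents that add atoms: 2,2-dimethoxypropane, COC(C)(C)OC
Why: Acid-catalysed transketalisation of the catechol, driven by removal of methanol; any aldehyde dimethyl acetal reverts on aqueous work-up. The ketal has no acidic C–H and should withstand organolithiums, fluoride, hydride and the later oxidants.

Step 2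
Reactants: 2 2,2-dimethyl-1,3-benzodioxole-5-carbaldehyde; 3 Danishefsky's diene [(E)-1-methoxy-3-(trimethylsilyloxy)buta-1,3-diene]
Product: 5 2-(2,2-dimethyl-1,3-benzodioxol-5-yl)-2,3-dihydro-4H-pyran-4-one (racemic), via cycloadduct 4 (not isolated)
Conditions: ZnCl2 (0.5 equiv), THF, rt; then TFA (cat.), CH2Cl2, 0 °C; aq NaHCO3
Reagents that add atoms: none
Why: Lewis-acid-promoted hetero-Diels–Alder reaction of an aldehyde with Danishefsky's diene; acid then cleaves the silyl enol ether of 4 and eliminates methanol to give the vinylogous ester. C2 forms racemic, which is sufficient because it becomes sp2 in step 9.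

Step 3
Reactants: 5 2-(2,2-dimethyl-1,3-benzodioxol-5-yl)-2,3-dihydro-4H-pyran-4-one
Product: 6 cis-2-(2,2-dimethyl-1,3-benzodioxol-5-yl)-3,4-dihydro-2H-pyran-4-ol (racemic)
Conditions: NaBH4, CeCl3·7H2O, MeOH, −78 → −40 °C; Et3N, aq NaHCO3
Reagents that add atoms: none
Why: Luche 1,2-reduction of the vinylogous ester carbonyl. Axial hydride delivery to the half-chair with a pseudo-equatorial aryl group should give the pseudo-equatorial alcohol, cis to the aryl group; the configuration is of no consequence because C4 is reoxidised in step 8.

Step 4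
Reactants: 6 cis-2-(2,2-dimethyl-1,3-benzodioxol-5-yl)-3,4-dihydro-2H-pyran-4-ol
Product: 7 cis-2-(2,2-dimethyl-1,3-benzodioxol-5-yl)-4-(triisopropylsilyloxy)-3,4-dihydro-2H-pyran (racemic)
Conditions: i-Pr3SiCl, imidazole, DMAP (cat.), DMF, rt → 40 °C
Reagents that add atoms: triisopropylsilyl chloride, CC(C)[Si](Cl)(C(C)C)C(C)C
Why: Standard silylation of a secondary allylic alcohol under basic conditions that spare the acid-labile enol ether. The triisopropylsilyl group is chosen because it is inert to t-BuLi and is removed by fluoride.

Step 5
Reactants: 7 cis-2-(2,2-dimethyl-1,3-benzodioxol-5-yl)-4-(triisopropylsilyloxy)-3,4-dihydro-2H-pyran; 8 dimethyl squarate (3,4-dimethoxycyclobut-3-ene-1,2-dione)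
Product: 11 4-[cis-2-(2,2-dimethyl-1,3-benzodioxol-5-yl)-4-(triisopropylsilyloxy)-3,4-dihydro-2H-pyran-6-yl]-2,3,4-trimethoxycyclobut-2-en-1-one (racemic; mixture at the cyclobutenone carbon), via vinyllithium 9 (not isolated), via lithium alkoxide 10 (not isolated)
Conditions: t-BuLi (1.1 equiv), THF, −78 → 0 °C, 30 min; recool to −78 °C, cannulate into 8 (1.2 equiv), THF, −78 °C; MeOTf (2 equiv), −78 → −20 °C; Et3N, aq NaHCO3; Et3N-deactivated silica
Reagents that add atoms: methyl trifluoromethanesulfonate, COS(=O)(=O)C(F)(F)F
Why: α-Lithiation of a cyclic enol ether at the sp2 C–H next to the ring oxygen, the reaction used for dihydropyrans and silylated glycals, gives vinyllithium 9; the small excess of t-BuLi is consumed by THF during the warming period, so no alkyllithium meets the squarate. Vinyllithiums add 1,2 to one of the two equivalent carbonyls of squarate esters at −78 °C, and the tertiary alkoxide 10 is O-methylated in the flask by MeOTf, so the acid-labile carbinol is never handled. The new quaternary centre forms as a mixture, which is without consequence because it becomes the aromatic C8.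

Step 6
Reactants: 11 4-[cis-2-(2,2-dimethyl-1,3-benzodioxol-5-yl)-4-(triisopropylsilyloxy)-3,4-dihydro-2H-pyran-6-yl]-2,3,4-trimethoxycyclobut-2-en-1-one
Product: 14 cis-2-(2,2-dimethyl-1,3-benzodioxol-5-yl)-6,7,8-trimethoxy-4-(triisopropylsilyloxy)chroman-5-ol (racemic), via dienylketene 12 (not isolated), via cyclohexadienone 13 (not isolated)
Conditions: toluene (degassed, 0.02 M), 110 °C, Ar, base-washed glassware
Reagents that add atoms: none
Why: Thermal 4π conrotatory opening of the cyclobutenone C1–C4 bond gives dienylketene 12; the C4 methoxyl, as the donor, rotates outward and the dihydropyranyl group inward, so its double bond lies next to the ketene. A thermal 6π disrotatory electrocyclization then joins the electrophilic ketene carbon to the nucleophilic β-carbon of the enol ether, forming C4a–C5 and closing the six-membered carbocycle (ring A) as cyclohexa-2,4-dienone 13. Loss of the C4a hydrogen to oxygen gives phenol 14 and makes the sequence irreversible. The closest known reaction type is the Moore rearrangement of 4-alkenyl-4-alkoxycyclobutenones to hydroquinone monoethers, here with a cyclic enol ether as the alkenyl group. No lasting stereocentre is created: the C4a centre of 13 is transient, and C2 and C4 are not touched, so their cis relation is carried through. The step needs torquoselectivity, which the oxygen donor at C4 secures and which is forgiving because a ketene with the wrong geometry recloses to 11. It also needs one site of closure, which is secured because only the enol-ether β-carbon is both six atoms from the ketene carbon and able to lose a hydrogen. The ketene carbon becomes C5–OH, the two vinylogous-ester carbons become C6 and C7, and the methylated carbinol carbon becomes C8–OMe, so the four oxygens of ring A arrive already differentiated.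

Step 7
Reactants: 14 cis-2-(2,2-dimethyl-1,3-benzodioxol-5-yl)-6,7,8-trimethoxy-4-(triisopropylsilyloxy)chroman-5-ol
Product: 15 cis-2-(2,2-dimethyl-1,3-benzodioxol-5-yl)-6,7,8-trimethoxychromane-4,5-diol (racemic)
Conditions: Bu4NF, THF, 0 °C → rt; pH 7 buffer
Reagents that add atoms: none
Why: Fluoride-induced Si–O cleavage. The basic, non-acidic medium avoids ionisation of the C4–O bond, which is benzylic to a very electron-rich ring; the diol is taken on without chromatography on acidic silica.

Step 8
Reactants: 15 cis-2-(2,2-dimethyl-1,3-benzodioxol-5-yl)-6,7,8-trimethoxychromane-4,5-diol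
Product: 16 2-(2,2-dimethyl-1,3-benzodioxol-5-yl)-5-hydroxy-6,7,8-trimethoxychroman-4-one (racemic)
Conditions: MnO2 (activated, excess), CH2Cl2, rt
Reagents that add atoms: none
Why: MnO2 oxidises benzylic alcohols selectively and tolerates free phenols, as in the oxidation of o-hydroxybenzyl alcohols to o-hydroxyaryl carbonyl compounds. The new ketone is held by a hydrogen bond to the C5 hydroxyl, and the C4 stereocentre is removed.

Step 9
Reactants: 16 2-(2,2-dimethyl-1,3-benzodioxol-5-yl)-5-hydroxy-6,7,8-trimethoxychroman-4-one
Product: 17 2-(2,2-dimethyl-1,3-benzodioxol-5-yl)-5-hydroxy-6,7,8-trimethoxy-4H-chromen-4-one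
Conditions: I2 (0.2 equiv), DMSO, 120 °C
Reagents that add atoms: none
Why: Iodine-catalysed dehydrogenation of a flavanone in DMSO: α-iodination of the enol and loss of HI give the C2=C3 bond, and DMSO reoxidises HI. Ring A has no free position for iodination, the last stereocentre (C2) disappears, and any partial loss of the ketal is harmless because step 10 removes it.

Step 10
Reactants: 17 2-(2,2-dimethyl-1,3-benzodioxol-5-yl)-5-hydroxy-6,7,8-trimethoxy-4H-chromen-4-one
Product: 18 sideritiflavone [2-(3,4-dihydroxyphenyl)-5-hydroxy-6,7,8-trimethoxy-4H-chromen-4-one]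
Conditions: TFA–H2O (9:1), rt
Reagents that add atoms: none
Why: Acid hydrolysis of the catechol isopropylidene ketal. The aryl methyl ethers and the hydrogen-bonded 5-hydroxyflavone are inert to aqueous TFA at room temperature.

## Compound list

1 | 3,4-dihydroxybenzaldehyde | O=Cc1ccc(O)c(O)c1 | starting material
2 | 2,2-dimethyl-1,3-benzodioxole-5-carbaldehyde | O=Cc1ccc2OC(C)(C)Oc2c1 | intermediate
3 | Danishefsky's diene, (E)-1-methoxy-3-(trimethylsilyloxy)buta-1,3-diene | CO/C=C/C(=C)O[Si](C)(C)C | starting material
4 | 2-(2,2-dimethyl-1,3-benzodioxol-5-yl)-6-methoxy-4-(trimethylsilyloxy)-3,6-dihydro-2H-pyran (racemic, mixture of diastereomers) | COC1C=C(O[Si](C)(C)C)CC(c2ccc3OC(C)(C)Oc3c2)O1 | intermediate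
5 | 2-(2,2-dimethyl-1,3-benzodioxol-5-yl)-2,3-dihydro-4H-pyran-4-one (racemic) | O=C1C=COC(c2ccc3OC(C)(C)Oc3c2)C1 | intermediate
6 | cis-2-(2,2-dimethyl-1,3-benzodioxol-5-yl)-3,4-dihydro-2H-pyran-4-ol (racemic) | C1=C[C@@H](O)C[C@@H](c2ccc3OC(C)(C)Oc3c2)O1 | intermediate
7 | cis-2-(2,2-dimethyl-1,3-benzodioxol-5-yl)-4-(triisopropylsilyloxy)-3,4-dihydro-2H-pyran (racemic) | C1=C[C@@H](O[Si](C(C)C)(C(C)C)C(C)C)C[C@@H](c2ccc3OC(C)(C)Oc3c2)O1 | intermediate
8 | dimethyl squarate, 3,4-dimethoxycyclobut-3-ene-1,2-dione | COC1=C(OC)C(=O)C1=O | starting material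
9 | [cis-2-(2,2-dimethyl-1,3-benzodioxol-5-yl)-4-(triisopropylsilyloxy)-3,4-dihydro-2H-pyran-6-yl]lithium (racemic) | [Li]C1=C[C@@H](O[Si](C(C)C)(C(C)C)C(C)C)C[C@@H](c2ccc3OC(C)(C)Oc3c2)O1 | intermediate
10 | lithium 1-[cis-2-(2,2-dimethyl-1,3-benzodioxol-5-yl)-4-(triisopropylsilyloxy)-3,4-dihydro-2H-pyran-6-yl]-2,3-dimethoxy-4-oxocyclobut-2-en-1-olate (racemic, mixture at the carbinol carbon) | [Li+].COC1=C(OC)C([O-])(C2=C[C@@H](O[Si](C(C)C)(C(C)C)C(C)C)C[C@@H](c3ccc4OC(C)(C)Oc4c3)O2)C1=O | intermediate
11 | 4-[cis-2-(2,2-dimethyl-1,3-benzodioxol-5-yl)-4-(triisopropylsilyloxy)-3,4-dihydro-2H-pyran-6-yl]-2,3,4-trimethoxycyclobut-2-en-1-one (racemic, mixture at the cyclobutenone carbon) | COC1=C(OC)C(OC)(C2=C[C@@H](O[Si](C(C)C)(C(C)C)C(C)C)C[C@@H](c3ccc4OC(C)(C)Oc4c3)O2)C1=O | intermediate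
12 | (Z)-4-[cis-2-(2,2-dimethyl-1,3-benzodioxol-5-yl)-4-(triisopropylsilyloxy)-3,4-dihydro-2H-pyran-6-yl]-2,3,4-trimethoxybuta-1,3-dien-1-one (racemic) | O=C=C(OC)/C(OC)=C(OC)\C1=C[C@@H](O[Si](C(C)C)(C(C)C)C(C)C)C[C@@H](c2ccc3OC(C)(C)Oc3c2)O1 | intermediate
13 | cis-2-(2,2-dimethyl-1,3-benzodioxol-5-yl)-6,7,8-trimethoxy-4-(triisopropylsilyloxy)-2,3,4,4a-tetrahydro-5H-chromen-5-one (racemic, C4a undefined) | COC1=C(OC)C(=O)C2[C@@H](O[Si](C(C)C)(C(C)C)C(C)C)C[C@@H](c3ccc4OC(C)(C)Oc4c3)OC2=C1OC | intermediate
14 | cis-2-(2,2-dimethyl-1,3-benzodioxol-5-yl)-6,7,8-trimethoxy-4-(triisopropylsilyloxy)chroman-5-ol (racemic) | COc1c(OC)c(O)c2[C@@H](O[Si](C(C)C)(C(C)C)C(C)C)C[C@@H](c3ccc4OC(C)(C)Oc4c3)Oc2c1OC | intermediate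
15 | cis-2-(2,2-dimethyl-1,3-benzodioxol-5-yl)-6,7,8-trimethoxychromane-4,5-diol (racemic) | COc1c(OC)c(O)c2[C@@H](O)C[C@@H](c3ccc4OC(C)(C)Oc4c3)Oc2c1OC | intermediate
16 | 2-(2,2-dimethyl-1,3-benzodioxol-5-yl)-5-hydroxy-6,7,8-trimethoxychroman-4-one (racemic) | COc1c(OC)c(O)c2C(=O)CC(c3ccc4OC(C)(C)Oc4c3)Oc2c1OC | intermediate
17 | 2-(2,2-dimethyl-1,3-benzodioxol-5-yl)-5-hydroxy-6,7,8-trimethoxy-4H-chromen-4-one | COc1c(OC)c(O)c2c(=O)cc(-c3ccc4OC(C)(C)Oc4c3)oc2c1OC | intermediate
18 | sideritiflavone, 2-(3,4-dihydroxyphenyl)-5-hydroxy-6,7,8-trimethoxy-4H-chromen-4-one | COc1c(OC)c(O)c2c(=O)cc(-c3ccc(O)c(O)c3)oc2c1OC | target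

## Step count and least certain steps

Total: 10 steps. Longest linear sequence: 10 steps, from 1 to 18; 3 and 8 are bought and enter in steps 2 and 5.

Step 6 (key step). The most likely failure is heterolysis or elimination at the C4–O bond during the heating, in dienone 13 or in product 14, driven by the peri phenol and the donor oxygens of ring A. A second risk is slow closure, because the silyloxy-bearing C4 crowds the reacting enol-ether carbon; the ketene then has time to dimerise or to be trapped by traces of water. The fallback moves the C4 oxidation in front of the ring expansion. Setting out from 11, buffered Bu4NF/AcOH in THF removes the silyl group to give 4-[cis-2-(2,2-dimethyl-1,3-benzodioxol-5-yl)-4-hydroxy-3,4-dihydro-2H-pyran-6-yl]-2,3,4-trimethoxycyclobut-2-en-1-one F1. MnO2 in CH2Cl2 oxidises the allylic alcohol to 4-[2-(2,2-dimethyl-1,3-benzodioxol-5-yl)-4-oxo-3,4-dihydro-2H-pyran-6-yl]-2,3,4-trimethoxycyclobut-2-en-1-one F2. Heating F2 in toluene runs the same ring opening and electrocyclization onto the α-carbon of a vinylogous ester, which has no leaving group at C4 and a smaller neighbour. The route is rejoined at flavanone 16, and steps 7 and 8 are no longer needed.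

Step 5. The most likely failure is competing deprotonation at the benzylic C2–H, which sits on the same oxygen as the vinylic C–H, and on the arene ortho to the ketal oxygens. Because the lithiated material is used without purification, every misplaced carbanion is carried into the squarate addition and lowers the purity of 11. Incomplete O-methylation of the hindered tertiary alkoxide is the second risk. The fallback makes the carbanion site unambiguous without any C–H deprotonation. Setting out from 7, oxidation of the enol ether with (C5H5NH)CrO3Cl (pyridinium chlorochromate) buffered with NaOAc in CH2Cl2 gives cis-6-(2,2-dimethyl-1,3-benzodioxol-5-yl)-4-(triisopropylsilyloxy)tetrahydro-2H-pyran-2-one F3. Enolisation with KN(SiMe3)2 in the presence of (PhO)2P(O)Cl in THF at −78 °C gives [cis-2-(2,2-dimethyl-1,3-benzodioxol-5-yl)-4-(triisopropylsilyloxy)-3,4-dihydro-2H-pyran-6-yl] diphenyl phosphate F4; trapping in the flask should outrun β-elimination of the silyloxy group. Coupling of F4 with Me3SnSnMe3 under Pd(PPh3)4 and LiCl in THF gives trimethyl[cis-2-(2,2-dimethyl-1,3-benzodioxol-5-yl)-4-(triisopropylsilyloxy)-3,4-dihydro-2H-pyran-6-yl]stannane F5, which can be purified. MeLi in THF at −78 °C then releases vinyllithium 9 free of other carbanions, and the route is rejoined there, with the addition to 8 and the methylation run as in step 5.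

Step 8. The most likely failure is oxidation of the hydroquinone-monoether ring itself (oxidative demethylation towards a quinone), or ionisation and dehydration of the flavan-4-ol on the oxide surface. The fallback masks the phenol before the alcohol is freed. Setting out from 14, MOMCl and i-Pr2NEt in CH2Cl2 give cis-2-(2,2-dimethyl-1,3-benzodioxol-5-yl)-6,7,8-trimethoxy-5-(methoxymethoxy)-4-(triisopropylsilyloxy)chromane F6. Bu4NF gives cis-2-(2,2-dimethyl-1,3-benzodioxol-5-yl)-6,7,8-trimethoxy-5-(methoxymethoxy)chroman-4-ol F7. Dess–Martin periodinane buffered with NaHCO3, now with no free phenol present, gives 2-(2,2-dimethyl-1,3-benzodioxol-5-yl)-6,7,8-trimethoxy-5-(methoxymethoxy)chroman-4-one F8. Dilute HCl in MeOH at room temperature cleaves the peri acetal, and the route is rejoined at 16.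

## Further compounds

F1 | step 6 | 4-[cis-2-(2,2-dimethyl-1,3-benzodioxol-5-yl)-4-hydroxy-3,4-dihydro-2H-pyran-6-yl]-2,3,4-trimethoxycyclobut-2-en-1-one | COC1=C(OC)C(OC)(C2=C[C@@H](O)C[C@@H](c3ccc4OC(C)(C)Oc4c3)O2)C1=O
F2 | step 6 | 4-[2-(2,2-dimethyl-1,3-benzodioxol-5-yl)-4-oxo-3,4-dihydro-2H-pyran-6-yl]-2,3,4-trimethoxycyclobut-2-en-1-one | COC1=C(OC)C(OC)(C2=CC(=O)CC(c3ccc4OC(C)(C)Oc4c3)O2)C1=O
F3 | step 5 | cis-6-(2,2-dimethyl-1,3-benzodioxol-5-yl)-4-(triisopropylsilyloxy)tetrahydro-2H-pyran-2-one | O=C1C[C@@H](O[Si](C(C)C)(C(C)C)C(C)C)C[C@@H](c2ccc3OC(C)(C)Oc3c2)O1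
F4 | step 5 | [cis-2-(2,2-dimethyl-1,3-benzodioxol-5-yl)-4-(triisopropylsilyloxy)-3,4-dihydro-2H-pyran-6-yl] diphenyl phosphate | O=P(Oc1ccccc1)(Oc1ccccc1)OC1=C[C@@H](O[Si](C(C)C)(C(C)C)C(C)C)C[C@@H](c2ccc3OC(C)(C)Oc3c2)O1
F5 | step 5 | trimethyl[cis-2-(2,2-dimethyl-1,3-benzodioxol-5-yl)-4-(triisopropylsilyloxy)-3,4-dihydro-2H-pyran-6-yl]stannane | C[Sn](C)(C)C1=C[C@@H](O[Si](C(C)C)(C(C)C)C(C)C)C[C@@H](c2ccc3OC(C)(C)Oc3c2)O1
F6 | step 8 | cis-2-(2,2-dimethyl-1,3-benzodioxol-5-yl)-6,7,8-trimethoxy-5-(methoxymethoxy)-4-(triisopropylsilyloxy)chromane | COCOc1c(OC)c(OC)c(OC)c2O[C@H](c3ccc4OC(C)(C)Oc4c3)C[C@H](O[Si](C(C)C)(C(C)C)C(C)C)c12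
F7 | step 8 | cis-2-(2,2-dimethyl-1,3-benzodioxol-5-yl)-6,7,8-trimethoxy-5-(methoxymethoxy)chroman-4-ol | COc1c(OC)c(OCOC)c2[C@@H](O)C[C@@H](c3ccc4OC(C)(C)Oc4c3)Oc2c1OC
F8 | step 8 | 2-(2,2-dimethyl-1,3-benzodioxol-5-yl)-6,7,8-trimethoxy-5-(methoxymethoxy)chroman-4-one | COc1c(OC)c(OCOC)c2C(=O)CC(c3ccc4OC(C)(C)Oc4c3)Oc2c1OC
A1 | alternative 1 | 2-(2,2-diphenyl-1,3-benzodioxol-5-yl)-5-hydroxy-6,7,8-trimethoxy-4H-chromen-4-one | COc1c(OC)c(O)c2c(=O)cc(-c3ccc4OC(c5ccccc5)(c5ccccc5)Oc4c3)oc2c1OC
A2 | alternative 1 | 6,8-dibromo-2-(2,2-diphenyl-1,3-benzodioxol-5-yl)-5-hydroxy-7-methoxy-4H-chromen-4-one | COc1c(Br)c(O)c2c(=O)cc(-c3ccc4OC(c5ccccc5)(c5ccccc5)Oc4c3)oc2c1Br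
A3 | alternative 1 | luteolin | O=c1cc(-c2ccc(O)c(O)c2)oc2cc(O)cc(O)c12
A4 | alternative 2 | 2-[3,4-bis(benzyloxy)phenyl]-5,6,7,8-tetramethoxy-4H-chromen-4-one | COc1c(OC)c(OC)c2c(=O)cc(-c3ccc(OCc4ccccc4)c(OCc4ccccc4)c3)oc2c1OC
A5 | alternative 2 | 2,3,4,5-tetramethoxy-6-(trimethylsilyl)phenyl trifluoromethanesulfonate | COc1c(OC)c(OC)c(OS(=O)(=O)C(F)(F)F)c([Si](C)(C)C)c1OC
A6 | alternative 2 | 3-[3,4-bis(benzyloxy)phenyl]prop-2-ynoic acid | OC(=O)C#Cc1ccc(OCc2ccccc2)c(OCc2ccccc2)c1
A7 | alternative 3 | 2-[4,5-bis(trimethylsilyloxy)cyclohexa-1,4-dien-1-yl]-5-hydroxy-6,7,8-trimethoxy-4H-chromen-4-one | COc1c(OC)c(O)c2c(=O)cc(C3=CCC(O[Si](C)(C)C)=C(O[Si](C)(C)C)C3)oc2c1OC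
A8 | alternative 3 | 2-ethynyl-5-hydroxy-6,7,8-trimethoxy-4H-chromen-4-one | COc1c(OC)c(O)c2c(=O)cc(C#C)oc2c1OC
A9 | alternative 3 | 2,3-bis(trimethylsilyloxy)buta-1,3-diene | C=C(O[Si](C)(C)C)C(=C)O[Si](C)(C)C
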